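**Retrosynthetic overview**
1. Numbering: ring C1 (CH carrying the chain), C2, C3 (CHBr), C4 (CClMe), C5, C6; chain C7 (C(Me)OH), C8, C9, C10 (CHOH), then isopropenyl. The plan rests on one feature: C4 and C7, the two methyl-bearing fully substituted carbons, face each other across the cyclohexane ring (C7 hangs on C1, para to C4). A temporary C8–C4 bond therefore turns C7–C8–C4 with its two methyl groups into the C6–C1–C2 edge of 2,6-dimethylphenol.
2. Ring halogens: from the C3=C4 alkene through an epoxide, a tertiary bromide and a bromonium ion opened by chloride. C10 carbinol: CBS reduction of an isopropenyl ketone. C8–C9: acetylide opening of a C7–C8 epoxide.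
3. C8–C4: hydroxide cleavage of the non-enolisable ketone of a bicyclo[2.2.2]oct-5-en-2-one, with allylic shift of the alkene to C3=C4.
4. Ring order: the single carbocycle is closed first, inside that bicycle, by the Diels–Alder reaction of the (S)-o-quinol acetate of 2,6-dimethylphenol with ethylene, and only then cut down to the monocycle. C7 comes from the resolved dienone and C1 from the facial course of the cycloaddition.

Key step: step 3

Atom labels C1–C10 in the Why lines are those of the target; locants inside compound names are systematic.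
Assumption: the racemic o-quinol acetate is stable enough at room temperature to be resolved on a chiral phase, and the absolute configuration of the enantiomer carried forward is confirmed by correlation at the hydroxy acid stage.

**Route**

Step 1
Reactants: 1 2,6-dimethylphenol
Product: 2 rac-6-acetoxy-2,6-dimethylcyclohexa-2,4-dien-1-one
Conditions: Pb(OAc)4, AcOH–CH2Cl2, 0 → 20 °C
Reagents that add atoms: lead tetraacetate, CC(=O)O[Pb](OC(C)=O)(OC(C)=O)OC(C)=O
Why: Wessely acetoxylation, in which the aryloxylead triacetate passes an acetate ligand to the methyl-bearing ortho carbon and so dearomatises the phenol to the o-quinol acetate (the two ortho positions are equivalent; the new quaternary centre is formed racemic).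

Step 2
Reactants: 2 rac-6-acetoxy-2,6-dimethylcyclohexa-2,4-dien-1-one
Product: 3 (S)-6-acetoxy-2,6-dimethylcyclohexa-2,4-dien-1-one
Conditions: preparative SFC, amylose tris(3,5-dimethylphenylcarbamate) phase (Chiralpak AD-H), CO2/i-PrOH, 25 °C
Reagents that add atoms: none
Why: Resolution of enantiomers by chromatography on a chiral stationary phase, workable because the quaternary acetoxy carbon has no epimerisation pathway and the 2-methyl group slows dimerisation; this fixes the absolute configuration of the later C7.

Step 3
Reactants: 3 (S)-6-acetoxy-2,6-dimethylcyclohexa-2,4-dien-1-one; 4 ethylene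
Product: 5 (1R,3S,4S)-1,3-dimethyl-2-oxobicyclo[2.2.2]oct-5-en-3-yl acetate (acetoxy on the side of the CH2CH2 bridge, its geminal methyl on the side of the CH=CH bridge)
Conditions: ethylene (60 bar), toluene (0.05 M), BHT, 110 °C, autoclave
Reagents that add atoms: none
Why: A concerted, thermally allowed [4+2] cycloaddition in which the electron-poor 2,4-dienone 3 is the diene and ethylene the 2π partner; the closest known reaction type is the Diels–Alder reaction of Wessely o-quinol acetates and masked o-benzoquinones with alkenes. The six-membered carbocycle C1–C6 is closed by cycloaddition, the new bonds C1–C6 and C4–C5 joining the diene termini to ethylene, and the ring is born inside a bicyclo[2.2.2]oct-5-en-2-one whose third bridge is C7–C8. The two new stereocentres, the bridgeheads C1 and C4, are fixed together by the face of the diene that ethylene takes, and this is controlled by the existing quaternary centre C7: dienophiles add to such dienones on the face that carries the acetoxy group, anti to the methyl group, the same oxygen-directed contrasteric preference shown by 5-acetoxycyclopentadiene. That places the acetoxy group syn to the new ethano bridge and gives the C1/C7 relationship of the target through ring geometry. π-Facial selectivity is the only selectivity required, because ethylene is symmetrical, so neither regiochemistry nor endo/exo orientation has to be controlled. Self-dimerisation of 3 is held back by its 2-methyl group, by dilution and by the large excess of ethylene under pressure.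

Step 4
Reactants: 5 (1R,3S,4S)-1,3-dimethyl-2-oxobicyclo[2.2.2]oct-5-en-3-yl acetate
Product: 6 (1R,3S,4S)-3-hydroxy-1,3-dimethylbicyclo[2.2.2]oct-5-en-2-one
Conditions: K2CO3 (cat.), MeOH, 0 → 20 °C
Reagents that add atoms: none
Why: Base-catalysed transesterification (methanolysis) of the tertiary acetate; the ketone has no α-hydrogen, so nothing can epimerise.

Step 5
Reactants: 6 (1R,3S,4S)-3-hydroxy-1,3-dimethylbicyclo[2.2.2]oct-5-en-2-one
Product: 7 (1R,3S,4S)-3-(1-ethoxyethoxy)-1,3-dimethylbicyclo[2.2.2]oct-5-en-2-one (both epimers at the acetal carbon)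
Conditions: ethyl vinyl ether, PPTS (cat.), CH2Cl2, 20 °C
Reagents that add atoms: ethyl vinyl ether, C=COCC
Why: Acid-catalysed addition of the tertiary alcohol to the vinyl ether gives a base-stable mixed acetal, so that in the next step the oxygen on C7 is not an alkoxide next to the ketone (which would slow hydroxide addition and open the way to α-ketol rearrangement).

Step 6
Reactants: 7 (1R,3S,4S)-3-(1-ethoxyethoxy)-1,3-dimethylbicyclo[2.2.2]oct-5-en-2-one
Product: 9 (2S)-2-hydroxy-2-[(1S)-4-methylcyclohex-3-en-1-yl]propanoic acid, via ethoxyethyl-protected acid 8 (not isolated)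
Conditions: KOt-Bu, H2O (0.3 equiv per KOt-Bu), DMSO–THF, 20 → 45 °C; then 1 M HCl to pH 2, THF, 20 °C
Reagents that add atoms: water, O
Why: Haller–Bauer-type cleavage of a non-enolisable ketone by hydroxide (KOt-Bu/H2O, "anhydrous hydroxide"): hydroxide adds to the C8 carbonyl and the tetrahedral intermediate breaks the C8–C4 bond, since only C4 gives a carbanion stabilised as an allyl anion by the C2=C3 π bond (C7 bears oxygen and would not); tert-butanol should protonate the anion at its less substituted end C2, leaving the trisubstituted alkene at C3=C4, the acidic work-up hydrolyses the acetal, and C1 and C7 are untouched, so their relationship from step 3 is kept.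

Step 7
Reactants: 9 (2S)-2-hydroxy-2-[(1S)-4-methylcyclohex-3-en-1-yl]propanoic acid
Product: 10 (2S)-2-[(1S)-4-methylcyclohex-3-en-1-yl]propane-1,2-diol
Conditions: LiAlH4, THF, 0 → 65 °C; aqueous NaOH work-up
Reagents that add atoms: none
Why: Hydride reduction of the carboxylic acid to the primary alcohol with LiAlH4, which leaves the isolated alkene and the tertiary alcohol unchanged.

Step 8
Reactants: 10 (2S)-2-[(1S)-4-methylcyclohex-3-en-1-yl]propane-1,2-diol
Product: 12 (2S)-2-methyl-2-[(1S)-4-methylcyclohex-3-en-1-yl]oxirane, via primary tosylate 11 (not isolated)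
Conditions: NaH (2.5 equiv), 1-(p-tolylsulfonyl)imidazole, THF, 0 → 20 °C
Reagents that add atoms: none
Why: One-pot epoxide formation from a 1,2-diol: the primary alkoxide is sulfonylated selectively and the tertiary alkoxide closes the oxirane by intramolecular Williamson displacement at C8, so the C7–O bond and its configuration are kept.

Step 9
Reactants: 12 (2S)-2-methyl-2-[(1S)-4-methylcyclohex-3-en-1-yl]oxirane; 13 2-methylbut-1-en-3-yne
Product: 15 (2R)-6-methyl-2-[(1S)-4-methylcyclohex-3-en-1-yl]hept-6-en-4-yn-2-ol, via lithium acetylide 14 (not isolated)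
Conditions: 13, n-BuLi, THF, −78 °C; then 12, DMPU, −20 → 45 °C; aq. NH4Cl
Reagents that add atoms: none
Why: SN2 opening of the 2,2-disubstituted epoxide by the lithium acetylide at the unsubstituted carbon C8 (DMPU raises the nucleophilicity so that no Lewis acid, which could rearrange the epoxide, is needed), forming C8–C9 without touching the C7–O bond.

Step 10
Reactants: 15 (2R)-6-methyl-2-[(1S)-4-methylcyclohex-3-en-1-yl]hept-6-en-4-yn-2-ol
Product: 17 (6R)-6-hydroxy-2-methyl-6-[(1S)-4-methylcyclohex-3-en-1-yl]hept-1-en-3-one, via dihydrofuran 16 (not isolated)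
Conditions: Ph3PAuNTf2 (3 mol%), THF–H2O (10:1), 40 °C; then PPTS (cat.)
Reagents that add atoms: water, O
Why: Gold-catalysed intramolecular hydroalkoxylation: the C7 hydroxyl adds 5-endo-dig to the activated alkyne at C10, and hydrolysis of the resulting 5-alkenyl-2,3-dihydrofuran gives the γ-hydroxy enone with the carbonyl fixed at C10 by ring size and not by the electronics of the enyne.

Step 11
Reactants: 17 (6R)-6-hydroxy-2-methyl-6-[(1S)-4-methylcyclohex-3-en-1-yl]hept-1-en-3-one
Product: 18 (3R,6R)-2-methyl-6-[(1S)-4-methylcyclohex-3-en-1-yl]hept-1-ene-3,6-diol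
Conditions: (S)-Me-CBS oxazaborolidine (20 mol%), catecholborane (2.5 equiv), toluene, −78 °C; MeOH, then aq. NaOH wash
Reagents that add atoms: none
Why: Corey–Bakshi–Shibata reduction: in the catalyst–borane–ketone complex the isopropenyl group takes the large-substituent position and the CH2 chain the small one, so the (S)-oxazaborolidine delivers hydride to give the (R)-carbinol at C10 (the free tertiary alcohol only consumes borane as its borate, and catecholborane at −78 °C does not hydroborate the alkenes).

Step 12
Reactants: 18 (3R,6R)-2-methyl-6-[(1S)-4-methylcyclohex-3-en-1-yl]hept-1-ene-3,6-diol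
Product: 19 (3R,6R)-2-methyl-6-[(1S)-4-methylcyclohex-3-en-1-yl]-3,6-bis(triethylsilyloxy)hept-1-ene
Conditions: TESOTf (2.6 equiv), 2,6-lutidine, CH2Cl2, −78 → 0 °C
Reagents that add atoms: triethylsilyl trifluoromethanesulfonate, CC[Si](CC)(CC)OS(=O)(=O)C(F)(F)F
Why: Silylation of both hydroxyl groups with the silyl triflate (needed for the tertiary one), so that neither oxygen can take part in the epoxide opening, the sulfonylation or the cationic step that follow.

Step 13
Reactants: 19 (3R,6R)-2-methyl-6-[(1S)-4-methylcyclohex-3-en-1-yl]-3,6-bis(triethylsilyloxy)hept-1-ene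
Product: 20 (3R,6R)-2-methyl-6-[(1S,3R,4S)-3,4-epoxy-4-methylcyclohexyl]-3,6-bis(triethylsilyloxy)hept-1-ene (epoxide oxygen trans to the side chain)
Conditions: D-fructose-derived Shi ketone (30 mol%), Oxone (2KHSO5·KHSO4·K2SO4), K2CO3, Bu4NHSO4 (cat.), MeCN–dimethoxymethane/aq. borate buffer, 0 °C
Reagents that add atoms: potassium peroxymonosulfate (KHSO5), OOS(=O)(=O)[O-].[K+]
Why: Shi epoxidation: the dioxirane of the fructose-derived ketone epoxidises the electron-rich trisubstituted ring alkene much faster than the 1,1-disubstituted alkene flanked by a silyloxy group, and catalyst control (the sense known for 1-substituted cyclohexenes, mapped onto C3=C4) should put the oxygen on the face anti to the side chain, for which the substrate itself has no useful bias; this sets C3 and C4 of the epoxide.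

Step 14
Reactants: 20 (3R,6R)-2-methyl-6-[(1S,3R,4S)-3,4-epoxy-4-methylcyclohexyl]-3,6-bis(triethylsilyloxy)hept-1-ene
Product: 22 (3R,6R)-6-[(1S,3R,4R)-4-bromo-3-hydroxy-4-methylcyclohexyl]-2-methyl-3,6-bis(triethylsilyloxy)hept-1-ene, via trimethylsilyl ether 21 (not isolated)
Conditions: TMSBr, 2,6-di-tert-butylpyridine (cat.), CH2Cl2, −78 °C; then citric acid (cat.), MeOH, 0 °C
Reagents that add atoms: bromotrimethylsilane, C[Si](C)(C)Br
Why: Opening of a trisubstituted epoxide by a halosilane: silylation of the epoxide oxygen and attack of bromide at the tertiary carbon C4 with inversion, a mode that is here both Markovnikov and trans-diaxial (Fürst–Plattner) for the chair with the side chain equatorial, gives the axial tertiary bromide syn to the side chain and the axial C3 silyl ether, which mild methanolysis frees while the triethylsilyl ethers stay; any syn-epoxide carried over gives a tertiary alcohol that is separated here.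

Step 15
Reactants: 22 (3R,6R)-6-[(1S,3R,4R)-4-bromo-3-hydroxy-4-methylcyclohexyl]-2-methyl-3,6-bis(triethylsilyloxy)hept-1-ene
Product: 24 (3R,6R)-6-[(1S,3S,4S)-3-bromo-4-chloro-4-methylcyclohexyl]-2-methyl-3,6-bis(triethylsilyloxy)hept-1-ene, via mesylate 23 (not isolated)
Conditions: Ms2O, Et3N, CH2Cl2, −30 °C; then Et4NCl, −30 → 0 °C
Reagents that add atoms: tetraethylammonium chloride, CC[N+](CC)(CC)CC.[Cl-]
Why: Substitution with neighbouring-group participation: the axial C3 mesylate is anti-periplanar to the axial C4 bromine, which displaces it to give a bromonium ion on the face syn to the side chain, and chloride is expected to open this ion at C4, the tertiary carbon that carries most of the positive charge, from the opposite face, so that both centres are inverted (bromine on C3 syn to the chain, chlorine on C4 anti, methyl axial) in a net 1,2-shift of bromine.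

Step 16
Reactants: 24 (3R,6R)-6-[(1S,3S,4S)-3-bromo-4-chloro-4-methylcyclohexyl]-2-methyl-3,6-bis(triethylsilyloxy)hept-1-ene
Product: 25 (3R,6R)-6-[(1S,3S,4S)-3-bromo-4-chloro-4-methylcyclohexyl]-2-methylhept-1-ene-3,6-diol
Conditions: HF·pyridine, pyridine, THF, 0 → 20 °C
Reagents that add atoms: none
Why: Fluoride-mediated cleavage of both silyl ethers under buffered, weakly acidic conditions that leave the secondary bromide, the tertiary chloride and the allylic alcohol untouched and avoid an alkoxide at C7, which could displace the C4 chloride.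

**Compound list**
1 | 2,6-dimethylphenol | Cc1cccc(C)c1O | starting material
2 | rac-6-acetoxy-2,6-dimethylcyclohexa-2,4-dien-1-one | CC1=CC=CC(C)(OC(C)=O)C1=O | intermediate
3 | (S)-6-acetoxy-2,6-dimethylcyclohexa-2,4-dien-1-one | CC1=CC=C[C@](C)(OC(C)=O)C1=O | intermediate
4 | ethylene | C=C | starting material
5 | (1R,3S,4S)-1,3-dimethyl-2-oxobicyclo[2.2.2]oct-5-en-3-yl acetate | O=C1[C@@](C)(OC(C)=O)[C@@H]2C=C[C@@]1(C)CC2 | intermediate
6 | (1R,3S,4S)-3-hydroxy-1,3-dimethylbicyclo[2.2.2]oct-5-en-2-one | O=C1[C@@](C)(O)[C@@H]2C=C[C@@]1(C)CC2 | intermediate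
7 | (1R,3S,4S)-3-(1-ethoxyethoxy)-1,3-dimethylbicyclo[2.2.2]oct-5-en-2-one | O=C1[C@@](C)(OC(C)OCC)[C@@H]2C=C[C@@]1(C)CC2 | intermediate
8 | (2S)-2-(1-ethoxyethoxy)-2-[(1S)-4-methylcyclohex-3-en-1-yl]propanoic acid (potassium salt in the flask) | OC(=O)[C@@](C)(OC(C)OCC)[C@H]1CCC(C)=CC1 | intermediate
9 | (2S)-2-hydroxy-2-[(1S)-4-methylcyclohex-3-en-1-yl]propanoic acid | OC(=O)[C@@](C)(O)[C@H]1CCC(C)=CC1 | intermediate
10 | (2S)-2-[(1S)-4-methylcyclohex-3-en-1-yl]propane-1,2-diol | OC[C@@](C)(O)[C@H]1CCC(C)=CC1 | intermediate
11 | (2S)-2-hydroxy-2-[(1S)-4-methylcyclohex-3-en-1-yl]propyl 4-methylbenzenesulfonate | Cc1ccc(cc1)S(=O)(=O)OC[C@@](C)(O)[C@H]2CCC(C)=CC2 | intermediate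
12 | (2S)-2-methyl-2-[(1S)-4-methylcyclohex-3-en-1-yl]oxirane | C1O[C@@]1(C)[C@H]2CCC(C)=CC2 | intermediate
13 | 2-methylbut-1-en-3-yne | C=C(C)C#C | starting material
14 | lithium 3-methylbut-3-en-1-yn-1-ide | [Li]C#CC(C)=C | intermediate
15 | (2R)-6-methyl-2-[(1S)-4-methylcyclohex-3-en-1-yl]hept-6-en-4-yn-2-ol | C=C(C)C#CC[C@@](C)(O)[C@H]1CCC(C)=CC1 | intermediate
16 | (2R)-2-methyl-2-[(1S)-4-methylcyclohex-3-en-1-yl]-5-(prop-1-en-2-yl)-2,3-dihydrofuran | C=C(C)C1=CC[C@@](C)(O1)[C@H]2CCC(C)=CC2 | intermediate
17 | (6R)-6-hydroxy-2-methyl-6-[(1S)-4-methylcyclohex-3-en-1-yl]hept-1-en-3-one | C=C(C)C(=O)CC[C@@](C)(O)[C@H]1CCC(C)=CC1 | intermediate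
18 | (3R,6R)-2-methyl-6-[(1S)-4-methylcyclohex-3-en-1-yl]hept-1-ene-3,6-diol | C=C(C)[C@H](O)CC[C@@](C)(O)[C@H]1CCC(C)=CC1 | intermediate
19 | (3R,6R)-2-methyl-6-[(1S)-4-methylcyclohex-3-en-1-yl]-3,6-bis(triethylsilyloxy)hept-1-ene | C=C(C)[C@H](O[Si](CC)(CC)CC)CC[C@@](C)(O[Si](CC)(CC)CC)[C@H]1CCC(C)=CC1 | intermediate
20 | (3R,6R)-2-methyl-6-[(1S,3R,4S)-3,4-epoxy-4-methylcyclohexyl]-3,6-bis(triethylsilyloxy)hept-1-ene | C=C(C)[C@H](O[Si](CC)(CC)CC)CC[C@@](C)(O[Si](CC)(CC)CC)[C@H]1CC[C@]2(C)O[C@@H]2C1 | intermediate
21 | (3R,6R)-6-[(1S,3R,4R)-4-bromo-4-methyl-3-(trimethylsilyloxy)cyclohexyl]-2-methyl-3,6-bis(triethylsilyloxy)hept-1-ene | C=C(C)[C@H](O[Si](CC)(CC)CC)CC[C@@](C)(O[Si](CC)(CC)CC)[C@H]1CC[C@@](C)(Br)[C@H](O[Si](C)(C)C)C1 | intermediate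
22 | (3R,6R)-6-[(1S,3R,4R)-4-bromo-3-hydroxy-4-methylcyclohexyl]-2-methyl-3,6-bis(triethylsilyloxy)hept-1-ene | C=C(C)[C@H](O[Si](CC)(CC)CC)CC[C@@](C)(O[Si](CC)(CC)CC)[C@H]1CC[C@@](C)(Br)[C@H](O)C1 | intermediate
23 | (3R,6R)-6-[(1S,3R,4R)-4-bromo-4-methyl-3-(methylsulfonyloxy)cyclohexyl]-2-methyl-3,6-bis(triethylsilyloxy)hept-1-ene | C=C(C)[C@H](O[Si](CC)(CC)CC)CC[C@@](C)(O[Si](CC)(CC)CC)[C@H]1CC[C@@](C)(Br)[C@H](OS(C)(=O)=O)C1 | intermediate
24 | (3R,6R)-6-[(1S,3S,4S)-3-bromo-4-chloro-4-methylcyclohexyl]-2-methyl-3,6-bis(triethylsilyloxy)hept-1-ene | C=C(C)[C@H](O[Si](CC)(CC)CC)CC[C@@](C)(O[Si](CC)(CC)CC)[C@H]1CC[C@](C)(Cl)[C@@H](Br)C1 | intermediate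
25 | (3R,6R)-6-[(1S,3S,4S)-3-bromo-4-chloro-4-methylcyclohexyl]-2-methylhept-1-ene-3,6-diol | C=C(C)[C@H](O)CC[C@@](C)(O)[C@H]1CC[C@](C)(Cl)[C@@H](Br)C1 | target

**Totals and risks**

Total step count: 16. Longest linear sequence: 16 steps (from 2,6-dimethylphenol; ethylene and the enyne are used as purchased).

Steps most likely to fail:

1. Step 6. The C8–C4 cleavage may be slow on this hindered, only moderately strained ketone, and the allyl anion may be protonated at C4 as well as at C2, which would leave part of the material with the alkene at C2=C3.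
Fallback, from 5 back to 9: direct irradiation of 5 (300 nm, benzene, 20 °C) should bring about the 1,3-acyl shift known for bicyclo[2.2.2]oct-5-en-2-ones. It gives the cis-fused cyclobutanone 7-acetoxy-3,7-dimethylbicyclo[4.2.0]oct-2-en-8-one F1, in which C8 has moved from C4 to C2 on the same face and the alkene already sits at C3=C4. NaOMe in MeOH at 0–20 °C then removes the acetate and opens the strained four-membered ketone at the C8–C2 bond, giving methyl (2S)-2-hydroxy-2-[(1S)-4-methylcyclohex-3-en-1-yl]propanoate F2. LiOH in aqueous THF hydrolyses F2 to 9. This path needs no protection of the alcohol and is driven by ring strain. It also generates the same allyl anion from its other terminus, so it gives the wanted alkene if protonation follows the departing acyl carbon, whereas step 6 gives it if protonation is charge-controlled.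

2. Step 15. Chloride may capture the bromonium ion at C3 instead of C4. That is the trans-diaxial mode of opening for the chair with the side chain equatorial, whereas attack at C4 leads to a diequatorial product, so this competition is real. It would keep bromine on C4 and put chlorine on C3.
Fallback, from 22 back to 24: the same ionisation then gives the trans-diaxial isomer (3R,6R)-6-[(1S,3R,4R)-4-bromo-3-chloro-4-methylcyclohexyl]-2-methyl-3,6-bis(triethylsilyloxy)hept-1-ene F3. F3 is not discarded. Heating it in a polar solvent (nitromethane, about 70 °C) applies the known diaxial–diequatorial 1,2-interchange of vicinal dihalides, in which each halogen moves to the neighbouring carbon on its own face through the same bridged ion pair, now under equilibrium control, and this should deliver 24. The stronger bond pair (tertiary C–Cl, secondary C–Br) and the polar medium favour the diequatorial isomer, but the axial methyl group of 24 works against it, so the equilibrium may lie on the side of F3. Unchanged F3 is separated and resubmitted.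

3. Step 3. Unactivated ethylene may add too slowly, so that dimerisation or thermal acetoxy migration of the dienone competes.
Fallback, from 3 back to 5: phenyl vinyl selenide, an electron-rich ethylene equivalent matched to the electron-poor dienone, is used in toluene at 60–80 °C. The cycloaddition should take the same acetoxy face and give 3-acetoxy-1,3-dimethyl-7-(phenylselanyl)bicyclo[2.2.2]oct-5-en-2-one F4 (selenium on the carbon next to the methyl-bearing bridgehead, either epimer). Radical reduction with Bu3SnH and AIBN in toluene at 80 °C, at high stannane concentration, then removes selenium and gives 5 without touching the ketone, the acetate or the alkene. A vinyl sulfone is avoided because reductive desulfonylation would also cleave the α-acetoxy ketone.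

**Further compounds**
F1 | step 6 | cis-fused 7-acetoxy-3,7-dimethylbicyclo[4.2.0]oct-2-en-8-one (configuration at the acetoxy carbon and the adjacent ring-fusion carbon as in 5) | O=C1[C@@](C)(OC(C)=O)[C@H]2CCC(C)=C[C@@H]12
F2 | step 6 | methyl (2S)-2-hydroxy-2-[(1S)-4-methylcyclohex-3-en-1-yl]propanoate | COC(=O)[C@@](C)(O)[C@H]1CCC(C)=CC1
F3 | step 15 | (3R,6R)-6-[(1S,3R,4R)-4-bromo-3-chloro-4-methylcyclohexyl]-2-methyl-3,6-bis(triethylsilyloxy)hept-1-ene | C=C(C)[C@H](O[Si](CC)(CC)CC)CC[C@@](C)(O[Si](CC)(CC)CC)[C@H]1CC[C@@](C)(Br)[C@H](Cl)C1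
F4 | step 3 | 3-acetoxy-1,3-dimethyl-7-(phenylselanyl)bicyclo[2.2.2]oct-5-en-2-one (ring stereocentres as in 5, either epimer at the selenium-bearing carbon) | O=C1[C@@](C)(OC(C)=O)[C@@H]2C=C[C@@]1(C)C([Se]c3ccccc3)C2
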